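Both decalin units are cut back to one aldehyde (19), whose bicycle rests on the ring-fusion bond C5–C10 (labdane numbering) between gem-dimethyl C4 and quaternary C10. An open-chain keto-enal (11) is folded in one amine-catalysed operation: the aldehyde-derived enamine (C5) adds to the β,β-disubstituted enone carbon C10, closing ring A, and the methyl ketone then condenses with the aldehyde (C7 to C6), closing ring B. This exploits the 1,5-relation of C6 and C8, C8 being the later exocyclic methylene carbon. Enone 13 is alkylated at C9, methylenated and reduced to 19, which is elaborated by Wittig and aldol–dehydration chemistry into acid and lactone halves joined by esterification.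

Key step: step 5

Assumption: labdane numbering (C1–C20) is used for atom labels in both decalin units; 11 is drawn as its E isomer, and any Z isomer formed with it is expected to converge on 13 because the enone equilibrates under the amine/acid conditions.

Step 1
Reactants: 1 3-methylbut-2-enal; 2 (3-bromopropoxy)(tert-butyl)dimethylsilane
Product: 5 6-[(tert-butyldimethylsilyl)oxy]-3,3-dimethylhexanal, via Grignard reagent 3 (not isolated), via silyl enol ether 4 (not isolated)
Conditions: 2, Mg, THF, 40 °C; then CuBr·SMe2 (5 mol %), Me3SiCl, 1, THF, −78 °C; aq. citric acid, 0 °C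
Reagents that add atoms: none
Why: Copper-catalysed conjugate addition of a Grignard reagent to an enal, accelerated by Me3SiCl which traps the enolate as 4, should build the quaternary carbon C4, and mild acid then frees the aldehyde while the primary silyl ether stays.

Step 2
Reactants: 5 6-[(tert-butyldimethylsilyl)oxy]-3,3-dimethylhexanal
Product: 6 6,6-dimethoxy-4,4-dimethylhexan-1-ol
Conditions: HC(OMe)3, MeOH, p-TsOH·H2O (cat.), 0 °C → rt
Reagents that add atoms: trimethyl orthoformate, COC(OC)OC
Why: Acid-catalysed acetalization with the orthoformate as water scavenger should protect the aldehyde while the same acid methanolyses the primary silyl ether, so the protecting pattern is swapped in one operation.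

Step 3
Reactants: 6 6,6-dimethoxy-4,4-dimethylhexan-1-ol
Product: 7 6-bromo-1,1-dimethoxy-3,3-dimethylhexane
Conditions: CBr4, PPh3, imidazole, CH2Cl2, 0 °C
Reagents that add atoms: tetrabromomethane, BrC(Br)(Br)Br
Why: Appel bromination converts the primary alcohol into the bromide under conditions that imidazole keeps free of acid, so the acetal should survive.

Step 4
Reactants: 7 6-bromo-1,1-dimethoxy-3,3-dimethylhexane; 8 (3E)-4-methoxypent-3-en-2-one
Product: 11 (7E)-3,3,7-trimethyl-9-oxodec-7-enal, via Grignard reagent 9 (not isolated), via tertiary alcohol 10 (not isolated)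
Conditions: 7, Mg, THF, 45 °C; 8, THF, −40 → 0 °C; then 1 M HCl, THF, rt
Reagents that add atoms: water, O
Why: Addition of the Grignard reagent to the carbonyl of the vinylogous ester followed by acid-promoted loss of water and enol ether hydrolysis (Stork–Danheiser transposition) should give the β,β-disubstituted enone, and the same acid frees the aldehyde.

Step 5
Reactants: 11 (7E)-3,3,7-trimethyl-9-oxodec-7-enal
Product: 13 (4aS,8aR)-5,5,8a-trimethyl-4a,5,6,7,8,8a-hexahydronaphthalen-2(1H)-one, via Michael adduct 12 (not isolated)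
Conditions: (R)-2-[diphenyl(trimethylsilyloxy)methyl]pyrrolidine (20 mol %), PhCO2H (20 mol %), toluene, rt → 40 °C; then p-TsOH·H2O (10 mol %), 60 °C
Reagents that add atoms: none
Why: Proposed new method: the pyrrolidine catalyst turns the aldehyde of 11 into an E-enamine whose carbon C5 adds to the β-carbon C10 of the acid-activated enone (ring A, 6-exo-trig, enolexo), and after hydrolysis to 12 the methyl ketone condenses with the aldehyde (C7 to C6, ring B, 6-enolendo-exo-trig aldol, then loss of water). The closest known reactions are the amine-catalysed intramolecular Michael addition of aldehydes to enones and the Robinson-type Michael/aldol annulation; neither has been shown for a β,β-disubstituted enone acceptor that creates a quaternary carbon beside a neopentyl centre, which is why the step is labelled. The gem-dimethyl group at C4 (Thorpe–Ingold effect) and the irreversible dehydration that drains the Michael equilibrium are expected to carry this congested bond formation. C5 is set by the catalyst, whose diphenyl(silyloxy)methyl group shields one enamine face so that the R catalyst should direct C10 to the Re face of C5; C10 is set relative to C5 by a chair transition state in which the enamine and enone arms are both equatorial, which gives the trans ring fusion. The step needs enantioface control, trans over cis fusion and Michael addition ahead of vinylogous aldol addition of the enone γ-carbons to the aldehyde; the first two rest on catalyst and chair, the third on the aldehyde being the only carbonyl that forms an enamine fast, and the aldol regiochemistry is secured because only C7 can reach C6 in a six-membered ring.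

Step 6
Reactants: 13 (4aS,8aR)-5,5,8a-trimethyl-4a,5,6,7,8,8a-hexahydronaphthalen-2(1H)-one
Product: 15 methyl 2-[(1S,4aS,8aS)-5,5,8a-trimethyl-2-oxo-1,2,4a,5,6,7,8,8a-octahydronaphthalen-1-yl]acetate, via lithium dienolate 14 (not isolated)
Conditions: LiN(i-Pr)2, THF, −78 °C; BrCH2CO2Me, DMPU, −78 → −20 °C
Reagents that add atoms: methyl bromoacetate, COC(=O)CBr
Why: Kinetic deprotonation of the enone occurs at its only α' position (C9) to give the cross-conjugated dienolate, whose enolate alkylation by the reactive bromoacetate should take place anti to the axial angular methyl group, that is mainly from the α face (9-epi configuration, corrected in step 7).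

Step 7
Reactants: 15 methyl 2-[(1S,4aS,8aS)-5,5,8a-trimethyl-2-oxo-1,2,4a,5,6,7,8,8a-octahydronaphthalen-1-yl]acetate
Product: 17 methyl 2-[(1R,4aS,8aS)-5,5,8a-trimethyl-2-oxodecahydronaphthalen-1-yl]acetate, via 9-epi keto ester 16 (not isolated)
Conditions: H2 (1 atm), Pd/C, EtOAc, rt; filter; NaOMe (0.2 equiv), MeOH, rt
Reagents that add atoms: none
Why: Catalytic hydrogenation saturates the C6=C7 bond of the enone, and base-mediated epimerization through the C8/C9 enolate should then move the side chain into the equatorial β position (9α-H), the thermodynamically preferred arrangement next to the ketone of a trans-decalone.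

Step 8
Reactants: 17 methyl 2-[(1R,4aS,8aS)-5,5,8a-trimethyl-2-oxodecahydronaphthalen-1-yl]acetate
Product: 18 methyl 2-[(1S,4aS,8aS)-5,5,8a-trimethyl-2-methylidenedecahydronaphthalen-1-yl]acetate
Conditions: Ph3PCH3Br, KN(SiMe3)2, THF, 0 °C; then 17, 0 → 45 °C
Reagents that add atoms: methyltriphenylphosphonium bromide, C[P+](c1ccccc1)(c1ccccc1)c1ccccc1.[Br-]
Why: Wittig methylenation with the non-stabilized ylide is chemoselective for the ketone over the methyl ester and should install the exocyclic C8=C17 bond, after which C9 can no longer epimerize.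

Step 9
Reactants: 18 methyl 2-[(1S,4aS,8aS)-5,5,8a-trimethyl-2-methylidenedecahydronaphthalen-1-yl]acetate
Product: 19 2-[(1S,4aS,8aS)-5,5,8a-trimethyl-2-methylidenedecahydronaphthalen-1-yl]acetaldehyde
Conditions: (i-Bu)2AlH (1.05 equiv), CH2Cl2, −78 °C; aq. potassium sodium tartrate (KNaC4H4O6)
Reagents that add atoms: none
Why: Partial hydride reduction of the methyl ester at low temperature should stop at the tetrahedral aluminium hemiacetal, which releases the aldehyde on work-up.

Step 10
Reactants: 20 [2-(1,3-dioxolan-2-yl)ethyl]triphenylphosphonium bromide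
Product: 22 methyl 3-(1,3-dioxolan-2-yl)-2-(triphenyl-λ5-phosphanylidene)propanoate, via phosphonium ylide 21 (not isolated)
Conditions: NaN(SiMe3)2 (2 equiv), THF, −78 °C; ClCO2Me (1 equiv), −78 °C → rt
Reagents that add atoms: methyl chloroformate, COC(Cl)=O
Why: C-acylation of the non-stabilized ylide by the chloroformate and deprotonation of the resulting acylphosphonium salt by the second equivalent of base should give the ester-stabilized α-substituted ylide.

Step 11
Reactants: 19 2-[(1S,4aS,8aS)-5,5,8a-trimethyl-2-methylidenedecahydronaphthalen-1-yl]acetaldehyde; 22 methyl 3-(1,3-dioxolan-2-yl)-2-(triphenyl-λ5-phosphanylidene)propanoate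
Product: 23 methyl (2E)-2-(1,3-dioxolan-2-ylmethyl)-4-[(1S,4aS,8aS)-5,5,8a-trimethyl-2-methylidenedecahydronaphthalen-1-yl]but-2-enoate
Conditions: toluene, 100 °C
Reagents that add atoms: none
Why: Wittig olefination of an aliphatic aldehyde with an α-substituted ester-stabilized ylide should give the trisubstituted enoate with the ester trans to the alkyl chain (12E), as is usual for stabilized ylides.

Step 12
Reactants: 23 methyl (2E)-2-(1,3-dioxolan-2-ylmethyl)-4-[(1S,4aS,8aS)-5,5,8a-trimethyl-2-methylidenedecahydronaphthalen-1-yl]but-2-enoate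
Product: 24 (2E)-2-(1,3-dioxolan-2-ylmethyl)-4-[(1S,4aS,8aS)-5,5,8a-trimethyl-2-methylidenedecahydronaphthalen-1-yl]but-2-enoic acid
Conditions: LiOH, THF/MeOH/H2O, 50 °C; then cold 0.5 M HCl to pH 4
Reagents that add atoms: lithium hydroxide, [Li+].[OH-]
Why: Saponification of the methyl ester leaves the base-stable dioxolane and the alkenes untouched, and acidification only to pH 4 in the cold should keep the acetal.

Step 13
Reactants: 25 (4R)-4-hydroxyoxolan-2-one
Product: 26 (4R)-4-[(tert-butyldimethylsilyl)oxy]oxolan-2-one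
Conditions: t-BuMe2SiCl, imidazole, DMF, rt
Reagents that add atoms: tert-butylchlorodimethylsilane, CC(C)(C)[Si](C)(C)Cl
Why: Imidazole-promoted silylation protects the secondary alcohol without touching the stereocentre.

Step 14
Reactants: 26 (4R)-4-[(tert-butyldimethylsilyl)oxy]oxolan-2-one; 19 2-[(1S,4aS,8aS)-5,5,8a-trimethyl-2-methylidenedecahydronaphthalen-1-yl]acetaldehyde
Product: 28 (3R,4R)-4-[(tert-butyldimethylsilyl)oxy]-3-{1-hydroxy-2-[(1S,4aS,8aS)-5,5,8a-trimethyl-2-methylidenedecahydronaphthalen-1-yl]ethyl}oxolan-2-one as both carbinol epimers, via lithium enolate 27 (not isolated)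
Conditions: LiN(SiMe3)2, THF, −78 °C; 19, −78 °C; AcOH quench at −78 °C
Reagents that add atoms: none
Why: Aldol addition of the lithium lactone enolate, kept at −78 °C so that β-elimination of silyloxide stays slow, should occur anti to the neighbouring silyloxy group, and both carbinol epimers are usable because this centre is removed in step 15.

Step 15
Reactants: 28 (3R,4R)-4-[(tert-butyldimethylsilyl)oxy]-3-{1-hydroxy-2-[(1S,4aS,8aS)-5,5,8a-trimethyl-2-methylidenedecahydronaphthalen-1-yl]ethyl}oxolan-2-one
Product: 30 (3E,4R)-4-[(tert-butyldimethylsilyl)oxy]-3-{2-[(1S,4aS,8aS)-5,5,8a-trimethyl-2-methylidenedecahydronaphthalen-1-yl]ethylidene}oxolan-2-one, via mesylate 29 (not isolated)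
Conditions: MeSO2Cl, Et3N, CH2Cl2, −20 → 0 °C; then DBU, 0 °C → rt
Reagents that add atoms: none
Why: Mesylation of the aldol hydroxyl and base-induced E1cB elimination should give the conjugated α-alkylidene lactone as its thermodynamically favoured E isomer, the sulfonate leaving far more readily than the β-silyloxy group.

Step 16
Reactants: 30 (3E,4R)-4-[(tert-butyldimethylsilyl)oxy]-3-{2-[(1S,4aS,8aS)-5,5,8a-trimethyl-2-methylidenedecahydronaphthalen-1-yl]ethylidene}oxolan-2-one
Product: 31 (3E,4R)-4-hydroxy-3-{2-[(1S,4aS,8aS)-5,5,8a-trimethyl-2-methylidenedecahydronaphthalen-1-yl]ethylidene}oxolan-2-one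
Conditions: HF·pyridine, THF, 0 °C → rt
Reagents that add atoms: none
Why: Fluoride-mediated desilylation under weakly acidic conditions should free the allylic alcohol while avoiding the base-induced loss of the C14 oxygen that would give the conjugated 11,13-diene.

Step 17
Reactants: 24 (2E)-2-(1,3-dioxolan-2-ylmethyl)-4-[(1S,4aS,8aS)-5,5,8a-trimethyl-2-methylidenedecahydronaphthalen-1-yl]but-2-enoic acid; 31 (3E,4R)-4-hydroxy-3-{2-[(1S,4aS,8aS)-5,5,8a-trimethyl-2-methylidenedecahydronaphthalen-1-yl]ethylidene}oxolan-2-one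
Product: 32 (3E,4R)-2-oxo-3-{2-[(1S,4aS,8aS)-5,5,8a-trimethyl-2-methylidenedecahydronaphthalen-1-yl]ethylidene}oxolan-4-yl (2E)-2-(1,3-dioxolan-2-ylmethyl)-4-[(1S,4aS,8aS)-5,5,8a-trimethyl-2-methylidenedecahydronaphthalen-1-yl]but-2-enoate
Conditions: EDC·HCl, DMAP, CH2Cl2, 0 °C → rt
Reagents that add atoms: none
Why: Carbodiimide-mediated Steglich esterification with DMAP as acyl-transfer catalyst should couple the unsaturated acid with the secondary allylic alcohol with retention at C14, since the C–O bond of the alcohol is not broken.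

Step 18
Reactants: 32 (3E,4R)-2-oxo-3-{2-[(1S,4aS,8aS)-5,5,8a-trimethyl-2-methylidenedecahydronaphthalen-1-yl]ethylidene}oxolan-4-yl (2E)-2-(1,3-dioxolan-2-ylmethyl)-4-[(1S,4aS,8aS)-5,5,8a-trimethyl-2-methylidenedecahydronaphthalen-1-yl]but-2-enoate
Product: 33 (3E,4R)-2-oxo-3-{2-[(1S,4aS,8aS)-5,5,8a-trimethyl-2-methylidenedecahydronaphthalen-1-yl]ethylidene}oxolan-4-yl (2E)-2-(2-oxoethyl)-4-[(1S,4aS,8aS)-5,5,8a-trimethyl-2-methylidenedecahydronaphthalen-1-yl]but-2-enoate
Conditions: 1 M HCl, THF, 0 °C → rt
Reagents that add atoms: water, O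
Why: Acid-catalysed acetal hydrolysis should free the aldehyde, while the two esters and the 1,1-disubstituted alkenes are expected to tolerate dilute acid at or below room temperature.

Compound list
1 | 3-methylbut-2-enal | CC(C)=CC=O | starting material
2 | (3-bromopropoxy)(tert-butyl)dimethylsilane | CC(C)(C)[Si](C)(C)OCCCBr | starting material
3 | {3-[(tert-butyldimethylsilyl)oxy]propyl}magnesium bromide | CC(C)(C)[Si](C)(C)OCCC[Mg]Br | intermediate
4 | tert-butyl({4,4-dimethyl-6-[(trimethylsilyl)oxy]hex-5-en-1-yl}oxy)dimethylsilane (enol ether geometry not defined) | CC(C)(C)[Si](C)(C)OCCCC(C)(C)C=CO[Si](C)(C)C | intermediate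
5 | 6-[(tert-butyldimethylsilyl)oxy]-3,3-dimethylhexanal | CC(C)(C)[Si](C)(C)OCCCC(C)(C)CC=O | intermediate
6 | 6,6-dimethoxy-4,4-dimethylhexan-1-ol | COC(OC)CC(C)(C)CCCO | intermediate
7 | 6-bromo-1,1-dimethoxy-3,3-dimethylhexane | COC(OC)CC(C)(C)CCCBr | intermediate
8 | (3E)-4-methoxypent-3-en-2-one | CO/C(C)=C/C(C)=O | starting material
9 | (6,6-dimethoxy-4,4-dimethylhexyl)magnesium bromide | COC(OC)CC(C)(C)CCC[Mg]Br | intermediate
10 | (2E)-2,10,10-trimethoxy-4,8,8-trimethyldec-2-en-4-ol (racemic at the carbinol carbon) | COC(OC)CC(C)(C)CCCC(C)(O)/C=C(\C)OC | intermediate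
11 | (7E)-3,3,7-trimethyl-9-oxodec-7-enal | CC(=O)/C=C(\C)CCCC(C)(C)CC=O | intermediate
12 | (1S,2R)-2,6,6-trimethyl-2-(2-oxopropyl)cyclohexane-1-carbaldehyde | CC(=O)C[C@@]1(C)CCCC(C)(C)[C@@H]1C=O | intermediate
13 | (4aS,8aR)-5,5,8a-trimethyl-4a,5,6,7,8,8a-hexahydronaphthalen-2(1H)-one | O=C1C=C[C@H]2C(C)(C)CCC[C@]2(C)C1 | intermediate
14 | lithium 5,5,8a-trimethyl-4a,5,6,7,8,8a-hexahydronaphthalen-2-olate, the cross-conjugated dienolate of 13 with its ring-fusion centres unchanged | [Li]OC1=C[C@@]2(C)CCCC(C)(C)[C@@H]2C=C1 | intermediate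
15 | methyl 2-[(1S,4aS,8aS)-5,5,8a-trimethyl-2-oxo-1,2,4a,5,6,7,8,8a-octahydronaphthalen-1-yl]acetate (side chain α, trans to the angular methyl) | O=C1C=C[C@H]2C(C)(C)CCC[C@]2(C)[C@@H]1CC(=O)OC | intermediate
16 | methyl 2-[(1S,4aS,8aS)-5,5,8a-trimethyl-2-oxodecahydronaphthalen-1-yl]acetate (9-epi, side chain α) | O=C1CC[C@H]2C(C)(C)CCC[C@]2(C)[C@@H]1CC(=O)OC | intermediate
17 | methyl 2-[(1R,4aS,8aS)-5,5,8a-trimethyl-2-oxodecahydronaphthalen-1-yl]acetate (side chain β, cis to the angular methyl) | O=C1CC[C@H]2C(C)(C)CCC[C@]2(C)[C@H]1CC(=O)OC | intermediate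
18 | methyl 2-[(1S,4aS,8aS)-5,5,8a-trimethyl-2-methylidenedecahydronaphthalen-1-yl]acetate | C=C1CC[C@H]2C(C)(C)CCC[C@]2(C)[C@H]1CC(=O)OC | intermediate
19 | 2-[(1S,4aS,8aS)-5,5,8a-trimethyl-2-methylidenedecahydronaphthalen-1-yl]acetaldehyde | C=C1CC[C@H]2C(C)(C)CCC[C@]2(C)[C@H]1CC=O | intermediate
20 | [2-(1,3-dioxolan-2-yl)ethyl]triphenylphosphonium bromide | [Br-].C1COC(O1)CC[P+](c1ccccc1)(c1ccccc1)c1ccccc1 | starting material
21 | [2-(1,3-dioxolan-2-yl)ethylidene]triphenyl-λ5-phosphane | C1COC(O1)CC=P(c1ccccc1)(c1ccccc1)c1ccccc1 | intermediate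
22 | methyl 3-(1,3-dioxolan-2-yl)-2-(triphenyl-λ5-phosphanylidene)propanoate | COC(=O)C(CC1OCCO1)=P(c1ccccc1)(c1ccccc1)c1ccccc1 | intermediate
23 | methyl (2E)-2-(1,3-dioxolan-2-ylmethyl)-4-[(1S,4aS,8aS)-5,5,8a-trimethyl-2-methylidenedecahydronaphthalen-1-yl]but-2-enoate | C=C1CC[C@H]2C(C)(C)CCC[C@]2(C)[C@H]1C/C=C(\CC1OCCO1)C(=O)OC | intermediate
24 | (2E)-2-(1,3-dioxolan-2-ylmethyl)-4-[(1S,4aS,8aS)-5,5,8a-trimethyl-2-methylidenedecahydronaphthalen-1-yl]but-2-enoic acid | C=C1CC[C@H]2C(C)(C)CCC[C@]2(C)[C@H]1C/C=C(\CC1OCCO1)C(=O)O | intermediate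
25 | (4R)-4-hydroxyoxolan-2-one | O[C@H]1COC(=O)C1 | starting material
26 | (4R)-4-[(tert-butyldimethylsilyl)oxy]oxolan-2-one | CC(C)(C)[Si](C)(C)O[C@H]1COC(=O)C1 | intermediate
27 | lithium (4R)-4-[(tert-butyldimethylsilyl)oxy]-4,5-dihydrofuran-2-olate | [Li]OC1=C[C@@H](O[Si](C)(C)C(C)(C)C)CO1 | intermediate
28 | (3R,4R)-4-[(tert-butyldimethylsilyl)oxy]-3-{1-hydroxy-2-[(1S,4aS,8aS)-5,5,8a-trimethyl-2-methylidenedecahydronaphthalen-1-yl]ethyl}oxolan-2-one (both carbinol epimers) | CC(C)(C)[Si](C)(C)O[C@H]1COC(=O)[C@@H]1C(O)C[C@H]1C(=C)CC[C@H]2C(C)(C)CCC[C@]12C | intermediate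
29 | methanesulfonate ester of 28 at the side-chain hydroxyl (ring centres as in 28, both carbinol epimers) | CC(C)(C)[Si](C)(C)O[C@H]1COC(=O)[C@@H]1C(OS(C)(=O)=O)C[C@H]1C(=C)CC[C@H]2C(C)(C)CCC[C@]12C | intermediate
30 | (3E,4R)-4-[(tert-butyldimethylsilyl)oxy]-3-{2-[(1S,4aS,8aS)-5,5,8a-trimethyl-2-methylidenedecahydronaphthalen-1-yl]ethylidene}oxolan-2-one | CC(C)(C)[Si](C)(C)O[C@H]1COC(=O)/C1=C/C[C@H]1C(=C)CC[C@H]2C(C)(C)CCC[C@]12C | intermediate
31 | (3E,4R)-4-hydroxy-3-{2-[(1S,4aS,8aS)-5,5,8a-trimethyl-2-methylidenedecahydronaphthalen-1-yl]ethylidene}oxolan-2-one | O[C@H]1COC(=O)/C1=C/C[C@H]1C(=C)CC[C@H]2C(C)(C)CCC[C@]12C | intermediate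
32 | (3E,4R)-2-oxo-3-{2-[(1S,4aS,8aS)-5,5,8a-trimethyl-2-methylidenedecahydronaphthalen-1-yl]ethylidene}oxolan-4-yl (2E)-2-(1,3-dioxolan-2-ylmethyl)-4-[(1S,4aS,8aS)-5,5,8a-trimethyl-2-methylidenedecahydronaphthalen-1-yl]but-2-enoate | C=C1CC[C@H]2C(C)(C)CCC[C@]2(C)[C@H]1C/C=C(\CC1OCCO1)C(=O)O[C@H]1COC(=O)/C1=C/C[C@H]1C(=C)CC[C@H]2C(C)(C)CCC[C@]12C | intermediate
33 | (3E,4R)-2-oxo-3-{2-[(1S,4aS,8aS)-5,5,8a-trimethyl-2-methylidenedecahydronaphthalen-1-yl]ethylidene}oxolan-4-yl (2E)-2-(2-oxoethyl)-4-[(1S,4aS,8aS)-5,5,8a-trimethyl-2-methylidenedecahydronaphthalen-1-yl]but-2-enoate | C=C1CC[C@H]2C(C)(C)CCC[C@]2(C)[C@H]1C/C=C(\CC=O)C(=O)O[C@H]1COC(=O)/C1=C/C[C@H]1C(=C)CC[C@H]2C(C)(C)CCC[C@]12C | target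

Total step count: 18. Longest linear sequence: 14 steps (steps 1 to 9, then 14 to 18).

Steps most likely to fail

Step 5. The bond between the neopentyl enamine carbon and the disubstituted enone terminus may form too slowly, so that vinylogous aldol addition or catalyst decay takes over. The trans fusion or the enantiomeric purity may also be eroded by reversible Michael addition and epimerization at C5. The fallback sets out from 11 and gives up asymmetric catalysis in favour of forcing, achiral Robinson-type conditions (pyrrolidine 30 mol %, AcOH 30 mol %, toluene, reflux with water separation). These should give the racemic trans enone, that is 13 together with its mirror image (4aR,8aS)-5,5,8a-trimethyl-4a,5,6,7,8,8a-hexahydronaphthalen-2(1H)-one F1. The enantiomers are then separated by preparative chromatography on a chiral stationary phase, and the fallback comes back to the route at 13.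

Step 14. The lithium enolate of the β-silyloxy lactone may expel silyloxide before it meets the aldehyde, or the aldolate may revert during the later mesylation.

Step 18. During acetal cleavage the exocyclic double bonds may migrate into the rings, or the allylic C14 ester may ionize. The fallback sets out from 24 and moves the acid step in front of the coupling. The dioxolane is hydrolysed on the robust acid (1 M HCl, THF, rt) to (2E)-2-(2-oxoethyl)-4-[(1S,4aS,8aS)-5,5,8a-trimethyl-2-methylidenedecahydronaphthalen-1-yl]but-2-enoic acid F2. This is esterified with 31 through the mixed anhydride (2,4,6-trichlorobenzoyl chloride, Et3N, THF; then 31, DMAP, toluene, rt), so the fallback comes back at 33 with no acid treatment after the ester bond is made.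

Further compounds
F1 | step 5 | (4aR,8aS)-5,5,8a-trimethyl-4a,5,6,7,8,8a-hexahydronaphthalen-2(1H)-one (enantiomer of 13, formed with it as the racemate) | O=C1C=C[C@@H]2C(C)(C)CCC[C@@]2(C)C1
F2 | step 18 | (2E)-2-(2-oxoethyl)-4-[(1S,4aS,8aS)-5,5,8a-trimethyl-2-methylidenedecahydronaphthalen-1-yl]but-2-enoic acid | C=C1CC[C@H]2C(C)(C)CCC[C@]2(C)[C@H]1C/C=C(\CC=O)C(=O)O
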